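**Plan**

1. Numbering as in isochromene (O2, C1, C3–C8a; side chain C1′–C7′). Retrosynthetic cuts, in order: C5–Cl (late chlorination), O2–C3 (6-endo oxa-Michael of the C1 hydroxyl onto an enynone), C3–C1′ (Sonogashira), then C4a–C5 and C7–C8 together.
2. Enabling feature: in the carbocycle the ketone C6 lies between C5 and C7, and the enone β-carbon C4a (ketone oxidation level) and the carbinol C8 sit 1,3 across C8a. The ring is therefore a (3+3) union of an acetoin-derived C5–C6–C7 dinucleophile with a C4a-ketal/C8-aldehyde dielectrophile.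
3. Forward order: carbocycle first (one-pot ketal alkylation C5–C4a, titanium enediolate aldol C7–C8, loss of methanol), then the side chain on the alkyne, then the pyran ring by desilylation/cyclisation, then chlorine.
4. Stereochemistry: C8a from an Evans syn-aldol (its carbinol is later oxidised and ketalised); C7 and C8 from C8a in the chair-like aldol closure; C5′ from asymmetric hydrogenation of α-methylene-γ-butyrolactone; both E alkenes from Wittig and Takai olefinations.
5. Helpers and their removal: dimethyl ketal at C4a (keeps C8a from being a 1,3-dicarbonyl methine; leaves as methanol in the key step), oxazolidinone (step 7), silyl ethers (steps 10 and 17).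

Key step: step 10

Remark: 3-[(tert-butyldiphenylsilyl)oxy]propanoic acid (4) is taken as a catalogue compound; chlorine is introduced last because an α-chloro ketone would be exposed to Favorskii-type side reactions in the enolate chemistry of the key step.

**Route**

Step 1
Reactants: 1 3-hydroxybutan-2-one (acetoin, racemic)
Product: 2 3-[(trimethylsilyl)oxy]butan-2-one
Conditions: Me3SiCl, Et3N, CH2Cl2, 0 °C to rt
Reagents that add atoms: chlorotrimethylsilane, C[Si](C)(C)Cl
Why: Silylation of the free hydroxyl (silyl ether formation) masks it for the enolate chemistry of step 2 and places on O7 the Me3Si group that titanium exchanges in step 10; the stereocentre is racemic and is erased later.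

Step 2
Reactants: 2 3-[(trimethylsilyl)oxy]butan-2-one
Product: 3 2,3-bis[(trimethylsilyl)oxy]but-1-ene
Conditions: LiN(i-Pr)2, THF, −78 °C; then Me3SiCl, −78 °C to rt
Reagents that add atoms: chlorotrimethylsilane, C[Si](C)(C)Cl
Why: Kinetic deprotonation by the hindered amide base should occur at the methyl group and not at the silyloxy-bearing methine, and O-silylation then gives the less substituted silyl enol ether (kinetic enol silane formation), which fixes C5 as the first nucleophilic site.

Step 3
Reactants: 4 3-[(tert-butyldiphenylsilyl)oxy]propanoic acid; 5 (R)-4-benzyloxazolidin-2-one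
Product: 6 (R)-4-benzyl-3-{3-[(tert-butyldiphenylsilyl)oxy]propanoyl}oxazolidin-2-one
Conditions: t-BuCOCl, Et3N, THF, −20 °C; then lithium salt of 5 (n-BuLi, THF, −78 °C), to 0 °C
Reagents that add atoms: none
Why: N-Acylation of the lithiated oxazolidinone by the mixed pivalic anhydride of 4 is the standard entry to Evans imides and attaches the auxiliary that will set C8a.

Step 4
Reactants: 6 (R)-4-benzyl-3-{3-[(tert-butyldiphenylsilyl)oxy]propanoyl}oxazolidin-2-one; 7 3-(trimethylsilyl)prop-2-ynal
Product: 8 (R)-4-benzyl-3-[(2R,3R)-2-{[(tert-butyldiphenylsilyl)oxy]methyl}-3-hydroxy-5-(trimethylsilyl)pent-4-ynoyl]oxazolidin-2-one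
Conditions: n-Bu2BOTf, i-Pr2NEt, CH2Cl2, −78 to 0 °C; 7, −78 to 0 °C; H2O2, pH 7 buffer, MeOH
Reagents that add atoms: none
Why: Evans syn-aldol: the (Z)-boron enolate adds through a Zimmerman–Traxler chair on the face left open by the benzyl group, which should set C2 of the acyl chain (the future C8a) as R, together with a (3R)-carbinol that is only a precursor of the C4a ketone.

Step 5
Reactants: 8 (R)-4-benzyl-3-[(2R,3R)-2-{[(tert-butyldiphenylsilyl)oxy]methyl}-3-hydroxy-5-(trimethylsilyl)pent-4-ynoyl]oxazolidin-2-one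
Product: 9 (R)-4-benzyl-3-[(2R)-2-{[(tert-butyldiphenylsilyl)oxy]methyl}-3-oxo-5-(trimethylsilyl)pent-4-ynoyl]oxazolidin-2-one
Conditions: Dess–Martin periodinane, CH2Cl2, 0 °C to rt
Reagents that add atoms: none
Why: Dess–Martin oxidation of the propargylic carbinol gives the β-keto imide, whose methine should stay configurationally intact because allylic strain in the imide disfavours its enolisation (known behaviour of Evans β-keto imides).

Step 6
Reactants: 9 (R)-4-benzyl-3-[(2R)-2-{[(tert-butyldiphenylsilyl)oxy]methyl}-3-oxo-5-(trimethylsilyl)pent-4-ynoyl]oxazolidin-2-one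
Product: 10 (R)-4-benzyl-3-[(2R)-2-{[(tert-butyldiphenylsilyl)oxy]methyl}-3,3-dimethoxy-5-(trimethylsilyl)pent-4-ynoyl]oxazolidin-2-one
Conditions: MeOSiMe3 (excess), Me3SiOTf (5 mol %), CH2Cl2, −78 to −20 °C
Reagents that add atoms: methoxytrimethylsilane, CO[Si](C)(C)C
Why: Aprotic ketalisation with an alkoxysilane under catalytic Me3SiOTf converts the ynone carbonyl into the dimethyl ketal without a free alcohol that could add to the ynone in conjugate fashion; from here on C8a is no longer flanked by two carbonyl groups.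

Step 7
Reactants: 10 (R)-4-benzyl-3-[(2R)-2-{[(tert-butyldiphenylsilyl)oxy]methyl}-3,3-dimethoxy-5-(trimethylsilyl)pent-4-ynoyl]oxazolidin-2-one
Product: 11 (R)-2-{[(tert-butyldiphenylsilyl)oxy]methyl}-3,3-dimethoxy-5-(trimethylsilyl)pent-4-yn-1-ol
Conditions: LiBH4, MeOH (1 equiv), THF, 0 °C
Reagents that add atoms: none
Why: Reductive cleavage of the N-acyl oxazolidinone with LiBH4 gives the primary alcohol (future C8) and returns the auxiliary; ketal, silyl ether and alkynylsilane are inert to borohydride.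

Step 8
Reactants: 11 (R)-2-{[(tert-butyldiphenylsilyl)oxy]methyl}-3,3-dimethoxy-5-(trimethylsilyl)pent-4-yn-1-ol
Product: 12 (R)-2-{[(tert-butyldiphenylsilyl)oxy]methyl}-3,3-dimethoxypent-4-yn-1-ol
Conditions: K2CO3 (cat.), MeOH, rt
Reagents that add atoms: none
Why: Base-catalysed methanolysis cleaves only the C(sp)–Si bond, the primary TBDPS ether and the ketal being stable to K2CO3 in methanol, and frees the alkyne terminus for step 16.

Step 9
Reactants: 12 (R)-2-{[(tert-butyldiphenylsilyl)oxy]methyl}-3,3-dimethoxypent-4-yn-1-ol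
Product: 13 (S)-2-{[(tert-butyldiphenylsilyl)oxy]methyl}-3,3-dimethoxypent-4-ynal
Conditions: Dess–Martin periodinane, NaHCO3, CH2Cl2, 0 °C; used at once
Reagents that add atoms: none
Why: Buffered Dess–Martin oxidation should give the α-branched aldehyde without epimerisation, since the β-carbon is a ketal and the α-hydrogen has only ordinary aldehyde acidity.

Step 10
Reactants: 3 2,3-bis[(trimethylsilyl)oxy]but-1-ene; 13 (S)-2-{[(tert-butyldiphenylsilyl)oxy]methyl}-3,3-dimethoxypent-4-ynal
Product: 16 (4S,5R,6R)-4-{[(tert-butyldiphenylsilyl)oxy]methyl}-3-ethynyl-5,6-dihydroxy-6-methylcyclohex-2-en-1-one, via acyclic β-methoxy keto aldehyde 14 (not isolated), via cyclised β-methoxy ketone diol 15 (not isolated)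
Conditions: 3 (1.0 equiv), Me3SiOTf (0.1 equiv), CH2Cl2 (0.02 M), −78 °C; then TiCl4 (2.5 equiv), i-Pr2NEt (1.5 equiv), −78 to 0 °C; aq. NH4Cl
Reagents that add atoms: none
Why: Proposed new method: catalytic Me3SiOTf ionises the alkynyl dimethyl ketal of 13 to an oxocarbenium ion that is captured by the methylene terminus of enol silane 3 (C5–C4a; Mukaiyama-type addition to an acetal, which leaves a free aldehyde untouched), and TiCl4/i-Pr2NEt then exchanges the C7–OSiMe3 group for a titanium alkoxide, forms the five-membered titanium enediolate across O6/O7 and closes the ring by aldol addition of C7 to the C8 aldehyde, after which the β-methoxy group at C4a is lost on warming to give the endocyclic enone. The closest known reaction types are the TiCl4-mediated (3+3) cyclocondensations of silyl enol ether dinucleophiles with masked 1,3-dicarbonyl electrophiles and titanium enolate aldol additions of α-oxygenated ketones; new here is an acetoin-derived C5/C7 dinucleophile in a two-stage one-pot variant that stops at the non-aromatic aldol. The carbocycle closes in a 6-(enolendo)-exo-trig mode while C4a is still sp3, so no open-chain enone geometry has to be controlled. C7 and C8 are set relative to C8a in a chair-like transition state: the chelated enediolate places O7 pseudo-equatorial and the methyl group pseudo-axial, the aldehyde oxygen binds the same titanium and is therefore pseudo-axial and cis to O7, and the CH2OSi group at C8a stays pseudo-equatorial to avoid a 1,3-diaxial clash with that methyl group, which corresponds to the (7R,8R,8aS) array. The step needs chemoselectivity for ketal over aldehyde in the first stage (Me3SiOTf does not activate aldehydes toward enol silanes at −78 °C), enolisation toward C7 and not C5 in the second (favoured by the titanium alkoxide at O7, while a C5 enolate has no ring-forming pathway), and configurational stability at C8a (the C4a ketal keeps C8a from being a 1,3-dicarbonyl methine until the ring is closed).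

Step 11
Reactants: 17 α-methylene-γ-butyrolactone (3-methylenedihydrofuran-2(3H)-one)
Product: 18 (S)-3-methyldihydrofuran-2(3H)-one
Conditions: H2 (100 atm), Ru(OAc)2[(R)-BINAP] (0.5 mol %), CH2Cl2, 50 °C
Reagents that add atoms: none
Why: Asymmetric hydrogenation of the exocyclic alkene by the BINAP–ruthenium diacetate complex, directed by the lactone carbonyl, should give the (S)-α-methyl lactone (C5′); the (R)-ligand is the antipode expected to give this sense, and the sign of rotation of 18 is to be checked against the known lactone before the material is carried on.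

Step 12
Reactants: 18 (S)-3-methyldihydrofuran-2(3H)-one
Product: 19 (3S)-3-methyltetrahydrofuran-2-ol (anomers)
Conditions: i-Bu2AlH (1.05 equiv), CH2Cl2, −78 °C
Reagents that add atoms: none
Why: Half-reduction of the lactone to the lactol at −78 °C (stable aluminium hemiacetal) exposes the latent aldehyde without touching the α-stereocentre.

Step 13
Reactants: 19 (3S)-3-methyltetrahydrofuran-2-ol
Product: 20 (2E,4S)-6-hydroxy-2,4-dimethylhex-2-enal
Conditions: Ph3P=C(CH3)CHO, toluene, 90 °C
Reagents that add atoms: 2-(triphenylphosphoranylidene)propanal, CC(C=O)=P(c1ccccc1)(c1ccccc1)c1ccccc1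
Why: The lactol opens to the hydroxy aldehyde, which should undergo Wittig olefination with the formyl-stabilised ylide to give the (E)-trisubstituted enal (C3′=C4′); the enal product is too unreactive toward this ylide for a second olefination.

Step 14
Reactants: 20 (2E,4S)-6-hydroxy-2,4-dimethylhex-2-enal
Product: 21 (2E,4S)-6-[(tert-butyldimethylsilyl)oxy]-2,4-dimethylhex-2-enal
Conditions: t-BuMe2SiCl, imidazole, CH2Cl2, 0 °C to rt
Reagents that add atoms: tert-butyldimethylsilyl chloride, CC(C)(C)[Si](C)(C)Cl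
Why: Silylation of the primary alcohol (silyl ether formation) prevents oxa-Michael cyclisation onto the enal and protects O7′ through the chromium and palladium steps.

Step 15
Reactants: 21 (2E,4S)-6-[(tert-butyldimethylsilyl)oxy]-2,4-dimethylhex-2-enal
Product: 22 tert-butyl{[(3S,4E,6E)-7-iodo-3,5-dimethylhepta-4,6-dien-1-yl]oxy}dimethylsilane
Conditions: CrCl2 (6 equiv), CHI3 (2 equiv), THF/dioxane, 0 °C to rt
Reagents that add atoms: iodoform, IC(I)I
Why: Takai iodo-olefination of the enal with the chromium carbenoid formed from CrCl2 and CHI3 should give the (E)-vinyl iodide (C1′=C2′) and hence the (E,E)-dienyl iodide without touching C5′.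

Step 16
Reactants: 16 (4S,5R,6R)-4-{[(tert-butyldiphenylsilyl)oxy]methyl}-3-ethynyl-5,6-dihydroxy-6-methylcyclohex-2-en-1-one; 22 tert-butyl{[(3S,4E,6E)-7-iodo-3,5-dimethylhepta-4,6-dien-1-yl]oxy}dimethylsilane
Product: 23 (4S,5R,6R)-4-{[(tert-butyldiphenylsilyl)oxy]methyl}-3-[(3E,5E,7S)-9-[(tert-butyldimethylsilyl)oxy]-5,7-dimethylnona-3,5-dien-1-yn-1-yl]-5,6-dihydroxy-6-methylcyclohex-2-en-1-one
Conditions: Pd(PPh3)4 (5 mol %), CuI (10 mol %), Et3N, THF, rt
Reagents that add atoms: none
Why: Sonogashira coupling of the terminal alkyne with the vinyl iodide forms C3–C1′ with retention of alkene geometry; the tertiary amine cannot add to the enynone and the free diol is tolerated.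

Step 17
Reactants: 23 (4S,5R,6R)-4-{[(tert-butyldiphenylsilyl)oxy]methyl}-3-[(3E,5E,7S)-9-[(tert-butyldimethylsilyl)oxy]-5,7-dimethylnona-3,5-dien-1-yn-1-yl]-5,6-dihydroxy-6-methylcyclohex-2-en-1-one
Product: 25 (7R,8R,8aS)-7,8-dihydroxy-3-[(1E,3E,5S)-7-hydroxy-3,5-dimethylhepta-1,3-dien-1-yl]-7-methyl-1,7,8,8a-tetrahydro-6H-isochromen-6-one, via desilylated enynone tetraol 24 (not isolated)
Conditions: Bu4NF (3 equiv), THF, 0 °C to rt
Reagents that add atoms: none
Why: Fluoride removes both silyl ethers and the freed C1 hydroxyl should add to C3, the δ-terminus of the enynone, in a 6-endo-dig oxa-Michael (1,6-) addition, followed by protonation at C4 to give the dienol ether; the C8 hydroxyl cannot compete because its closure would give a bridged ring with a bridgehead alkene, and the stereocentres are untouched.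

Step 18
Reactants: 25 (7R,8R,8aS)-7,8-dihydroxy-3-[(1E,3E,5S)-7-hydroxy-3,5-dimethylhepta-1,3-dien-1-yl]-7-methyl-1,7,8,8a-tetrahydro-6H-isochromen-6-one
Product: 26 (7R,8R,8aS)-5-chloro-7,8-dihydroxy-3-[(1E,3E,5S)-7-hydroxy-3,5-dimethylhepta-1,3-dien-1-yl]-7-methyl-1,7,8,8a-tetrahydro-6H-isochromen-6-one
Conditions: N-chlorosuccinimide (1.05 equiv), CH2Cl2, −20 to 0 °C
Reagents that add atoms: N-chlorosuccinimide, O=C1CCC(=O)N1Cl
Why: Electrophilic chlorination (α-halogenation of a vinylogous ester) should occur at C5, the carbon that is α to the ketone and conjugated to the ring oxygen through C3=C4–C4a=C5, which is the position halogenated in azaphilone-type chromophores; no stereocentre is involved.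

**Compound list**

1 | 3-hydroxybutan-2-one (racemic) | CC(O)C(C)=O | starting material
2 | 3-[(trimethylsilyl)oxy]butan-2-one | CC(=O)C(C)O[Si](C)(C)C | intermediate
3 | 2,3-bis[(trimethylsilyl)oxy]but-1-ene | C=C(O[Si](C)(C)C)C(C)O[Si](C)(C)C | intermediate
4 | 3-[(tert-butyldiphenylsilyl)oxy]propanoic acid | OC(=O)CCO[Si](c1ccccc1)(c1ccccc1)C(C)(C)C | starting material
5 | (R)-4-benzyloxazolidin-2-one | O=C1N[C@H](Cc2ccccc2)CO1 | starting material
6 | (R)-4-benzyl-3-{3-[(tert-butyldiphenylsilyl)oxy]propanoyl}oxazolidin-2-one | O=C1N(C(=O)CCO[Si](c2ccccc2)(c2ccccc2)C(C)(C)C)[C@H](Cc2ccccc2)CO1 | intermediate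
7 | 3-(trimethylsilyl)prop-2-ynal | O=CC#C[Si](C)(C)C | starting material
8 | (R)-4-benzyl-3-[(2R,3R)-2-{[(tert-butyldiphenylsilyl)oxy]methyl}-3-hydroxy-5-(trimethylsilyl)pent-4-ynoyl]oxazolidin-2-one | O=C1N(C(=O)[C@H](CO[Si](c2ccccc2)(c2ccccc2)C(C)(C)C)[C@@H](O)C#C[Si](C)(C)C)[C@H](Cc2ccccc2)CO1 | intermediate
9 | (R)-4-benzyl-3-[(2R)-2-{[(tert-butyldiphenylsilyl)oxy]methyl}-3-oxo-5-(trimethylsilyl)pent-4-ynoyl]oxazolidin-2-one | O=C1N(C(=O)[C@H](CO[Si](c2ccccc2)(c2ccccc2)C(C)(C)C)C(=O)C#C[Si](C)(C)C)[C@H](Cc2ccccc2)CO1 | intermediate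
10 | (R)-4-benzyl-3-[(2R)-2-{[(tert-butyldiphenylsilyl)oxy]methyl}-3,3-dimethoxy-5-(trimethylsilyl)pent-4-ynoyl]oxazolidin-2-one | O=C1N(C(=O)[C@H](CO[Si](c2ccccc2)(c2ccccc2)C(C)(C)C)C(OC)(OC)C#C[Si](C)(C)C)[C@H](Cc2ccccc2)CO1 | intermediate
11 | (R)-2-{[(tert-butyldiphenylsilyl)oxy]methyl}-3,3-dimethoxy-5-(trimethylsilyl)pent-4-yn-1-ol | OC[C@H](CO[Si](c1ccccc1)(c1ccccc1)C(C)(C)C)C(OC)(OC)C#C[Si](C)(C)C | intermediate
12 | (R)-2-{[(tert-butyldiphenylsilyl)oxy]methyl}-3,3-dimethoxypent-4-yn-1-ol | OC[C@H](CO[Si](c1ccccc1)(c1ccccc1)C(C)(C)C)C(OC)(OC)C#C | intermediate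
13 | (S)-2-{[(tert-butyldiphenylsilyl)oxy]methyl}-3,3-dimethoxypent-4-ynal | O=C[C@H](CO[Si](c1ccccc1)(c1ccccc1)C(C)(C)C)C(OC)(OC)C#C | intermediate
14 | (2R)-2-{[(tert-butyldiphenylsilyl)oxy]methyl}-3-ethynyl-3-methoxy-5-oxo-6-[(trimethylsilyl)oxy]heptanal (C3 and C6 epimers; not isolated) | CC(O[Si](C)(C)C)C(=O)CC(OC)(C#C)[C@H](C=O)CO[Si](c1ccccc1)(c1ccccc1)C(C)(C)C | intermediate
15 | (2R,3R,4S)-4-{[(tert-butyldiphenylsilyl)oxy]methyl}-5-ethynyl-2,3-dihydroxy-5-methoxy-2-methylcyclohexan-1-one (C5 epimers; present as its titanium diolate; not isolated) | C#CC1(OC)CC(=O)[C@](C)(O)[C@H](O)[C@@H]1CO[Si](c2ccccc2)(c2ccccc2)C(C)(C)C | intermediate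
16 | (4S,5R,6R)-4-{[(tert-butyldiphenylsilyl)oxy]methyl}-3-ethynyl-5,6-dihydroxy-6-methylcyclohex-2-en-1-one | C#CC1=CC(=O)[C@](C)(O)[C@H](O)[C@@H]1CO[Si](c2ccccc2)(c2ccccc2)C(C)(C)C | intermediate
17 | α-methylene-γ-butyrolactone | C=C1CCOC1=O | starting material
18 | (S)-3-methyldihydrofuran-2(3H)-one | C[C@H]1CCOC1=O | intermediate
19 | (3S)-3-methyltetrahydrofuran-2-ol (anomers) | C[C@H]1CCOC1O | intermediate
20 | (2E,4S)-6-hydroxy-2,4-dimethylhex-2-enal | O=C/C(C)=C/[C@@H](C)CCO | intermediate
21 | (2E,4S)-6-[(tert-butyldimethylsilyl)oxy]-2,4-dimethylhex-2-enal | O=C/C(C)=C/[C@@H](C)CCO[Si](C)(C)C(C)(C)C | intermediate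
22 | tert-butyl{[(3S,4E,6E)-7-iodo-3,5-dimethylhepta-4,6-dien-1-yl]oxy}dimethylsilane | I/C=C/C(C)=C/[C@@H](C)CCO[Si](C)(C)C(C)(C)C | intermediate
23 | (4S,5R,6R)-4-{[(tert-butyldiphenylsilyl)oxy]methyl}-3-[(3E,5E,7S)-9-[(tert-butyldimethylsilyl)oxy]-5,7-dimethylnona-3,5-dien-1-yn-1-yl]-5,6-dihydroxy-6-methylcyclohex-2-en-1-one | CC(/C=C/C#CC1=CC(=O)[C@](C)(O)[C@H](O)[C@@H]1CO[Si](c2ccccc2)(c2ccccc2)C(C)(C)C)=C\[C@@H](C)CCO[Si](C)(C)C(C)(C)C | intermediate
24 | (4S,5R,6R)-5,6-dihydroxy-3-[(3E,5E,7S)-9-hydroxy-5,7-dimethylnona-3,5-dien-1-yn-1-yl]-4-(hydroxymethyl)-6-methylcyclohex-2-en-1-one (not isolated) | CC(/C=C/C#CC1=CC(=O)[C@](C)(O)[C@H](O)[C@@H]1CO)=C\[C@@H](C)CCO | intermediate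
25 | (7R,8R,8aS)-7,8-dihydroxy-3-[(1E,3E,5S)-7-hydroxy-3,5-dimethylhepta-1,3-dien-1-yl]-7-methyl-1,7,8,8a-tetrahydro-6H-isochromen-6-one | CC(/C=C/C1=CC2=CC(=O)[C@](C)(O)[C@H](O)[C@@H]2CO1)=C\[C@@H](C)CCO | intermediate
26 | (7R,8R,8aS)-5-chloro-7,8-dihydroxy-3-[(1E,3E,5S)-7-hydroxy-3,5-dimethylhepta-1,3-dien-1-yl]-7-methyl-1,7,8,8a-tetrahydro-6H-isochromen-6-one | CC(/C=C/C1=CC2=C(Cl)C(=O)[C@](C)(O)[C@H](O)[C@@H]2CO1)=C\[C@@H](C)CCO | target

**Step count and risks**

Total steps: 18. Longest linear sequence: 11 steps (steps 3–10, then 16–18).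

Steps most likely to fail:

1. Step 10 (proposed new method). In the titanium stage the ketone may enolise toward C5 and lose methoxide before ring closure, giving an open-chain enynone that cannot cyclise. The aldehyde may also epimerise at C8a, and in the first stage the oxocarbenium ion may lose a proton. The fallback sets out from 1 and 13 and comes back at 16; it reverses the order of the two bond formations with established Mukaiyama chemistry. Compound 1 is converted under thermodynamic silylation (Me3SiCl, NaI, Et3N, MeCN) into 2,3-bis[(trimethylsilyl)oxy]but-2-ene F1. A MgBr2·OEt2-mediated Mukaiyama aldol of F1 with 13 at −78 °C, with the aldehyde and a ketal oxygen chelated to magnesium to control C8 against C8a, should give (3R,4R,5S)-5-{[(tert-butyldiphenylsilyl)oxy]methyl}-4-hydroxy-6,6-dimethoxy-3-methyl-3-[(trimethylsilyl)oxy]oct-7-yn-2-one F2, the C7 epimers being separated by chromatography. In a separate step the methyl ketone of F2 is closed onto the ketal with Me3SiOTf/i-Pr2NEt (enol silane formed in the flask, intramolecular addition to the ketal), and DBU followed by dilute acid removes methanol and the silyl ether to give 16.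

2. Step 18. Chlorination may take place at C4 or on the dienyl chain instead of C5 (poor site selectivity), or go on to polychlorination. The fallback sets out from 3 and 13 and comes back at 26; it carries the chlorine from the start. Enol silane 3 is chlorinated with N-chlorosuccinimide to 1-chloro-3-[(trimethylsilyl)oxy]butan-2-one F3, which is converted with LiN(i-Pr)2/Me3SiCl into 1-chloro-2,3-bis[(trimethylsilyl)oxy]but-1-ene F4. Annulation of F4 with 13 under the conditions of step 10 would give (4S,5R,6R)-4-{[(tert-butyldiphenylsilyl)oxy]methyl}-2-chloro-3-ethynyl-5,6-dihydroxy-6-methylcyclohex-2-en-1-one F5. Sonogashira coupling with 22 gives (4S,5R,6R)-4-{[(tert-butyldiphenylsilyl)oxy]methyl}-3-[(3E,5E,7S)-9-[(tert-butyldimethylsilyl)oxy]-5,7-dimethylnona-3,5-dien-1-yn-1-yl]-2-chloro-5,6-dihydroxy-6-methylcyclohex-2-en-1-one F6, and Bu4NF as in step 17 then gives 26 directly.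

3. Step 17. Basic fluoride may cause retro-aldol opening of the β-hydroxy ketone or epimerisation at C8a, and the ring closure may be incomplete or take the 5-exo course. The fallback sets out from 23 and comes back at 25; it separates the two events and avoids base. Desilylation with HF·pyridine in THF/pyridine gives 24, which is isolated, and a π-acid-catalysed 6-endo cycloisomerisation with AgOTf (5 mol %) in CH2Cl2 then gives 25. No new compound arises.

Further compounds
F1 | step 10 | 2,3-bis[(trimethylsilyl)oxy]but-2-ene | CC(O[Si](C)(C)C)=C(C)O[Si](C)(C)C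
F2 | step 10 | (3R,4R,5S)-5-{[(tert-butyldiphenylsilyl)oxy]methyl}-4-hydroxy-6,6-dimethoxy-3-methyl-3-[(trimethylsilyl)oxy]oct-7-yn-2-one | CC(=O)[C@](C)(O[Si](C)(C)C)[C@H](O)[C@H](CO[Si](c1ccccc1)(c1ccccc1)C(C)(C)C)C(OC)(OC)C#C
F3 | step 18 | 1-chloro-3-[(trimethylsilyl)oxy]butan-2-one | CC(O[Si](C)(C)C)C(=O)CCl
F4 | step 18 | 1-chloro-2,3-bis[(trimethylsilyl)oxy]but-1-ene | ClC=C(O[Si](C)(C)C)C(C)O[Si](C)(C)C
F5 | step 18 | (4S,5R,6R)-4-{[(tert-butyldiphenylsilyl)oxy]methyl}-2-chloro-3-ethynyl-5,6-dihydroxy-6-methylcyclohex-2-en-1-one | C#CC1=C(Cl)C(=O)[C@](C)(O)[C@H](O)[C@@H]1CO[Si](c2ccccc2)(c2ccccc2)C(C)(C)C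
F6 | step 18 | (4S,5R,6R)-4-{[(tert-butyldiphenylsilyl)oxy]methyl}-3-[(3E,5E,7S)-9-[(tert-butyldimethylsilyl)oxy]-5,7-dimethylnona-3,5-dien-1-yn-1-yl]-2-chloro-5,6-dihydroxy-6-methylcyclohex-2-en-1-one | CC(/C=C/C#CC1=C(Cl)C(=O)[C@](C)(O)[C@H](O)[C@@H]1CO[Si](c2ccccc2)(c2ccccc2)C(C)(C)C)=C\[C@@H](C)CCO[Si](C)(C)C(C)(C)C
F0 | step 17 | none | none
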